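The runs are simulated on assumed constants.

The closed, stirred vessel holds E in solution under G at constant pressure; G dissolves as L, and L with E gives X.

| flask | E | G | remark | time |
|---|---|---|---|---|
| larch | 0.54 M | 29 mM (held) | run made earlier |  |
| cedar | 1.2 M | 29 mM (held) | run made earlier |  |
| flask | 0.80 M | 29 mM (held) |  | 3.0 d |

| run | time / d | X / % | E / % |
|---|---|---|---|
| larch | 0.208 | 22.7 | 9.2 |
| larch | 0.333 | 32.1 | 7.6 |
| larch | 0.625 | 51.5 | 5.6 |
| larch | 1.25 | 76.2 | 2.4 |
| larch | 2.50 | 91.5 | 0.3 |
| cedar | 0.500 | 40.4 | 7.5 |
| cedar | 1.04 | 67.1 | 3.5 |
| cedar | 1.25 | 73.3 | 3.7 |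
| cedar | 2.08 | 87.5 | 1.0 |
| cedar | 2.50 | 91.7 | 0.1 |

(readings scatter by 0.5 percentage points)

- at the start none of L is dissolved
- on the list of suspects stand: G <-> L; E + L -> X; E -> J; L -> Z; E <-> D; 2 L -> Q

1. X at 3.0 d, in percent of the E charged
2. the change that raises the amount of X at 3.0 d, in percent of the E charged most ("none" if none brings more than 2 percentage points) (Thursday's / Saturday's / none)
3. amount of X at 3.0 d, in percent of the E charged, after Thursday's

- Thursday's: doubling the transfer coefficient of G, all else as stated
- Saturday's: doubling the saturation concentration of G, all else as stated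

Take the main step first. With L steady, X grows by pseudo-first-order kinetics towards a ceiling c. The larch and cedar runs, charged with 0.54 M and 1.2 M, stand at 91.5% and 91.7% after 2.50 d, so the percent curve barely follows the charge. On such a curve, X at twice a given time t, divided by X at t, equals 1 + exp(−κt), whatever c is. The readings at 1.25 d and 2.50 d, averaged over both runs, give the pool constant κ, the fraction per day of what is still on its way to X that goes on to X: 1.20 d⁻¹.

Now add D. The larch run holds 2.4% of E at 1.25 d, yet it gains 15 percentage points of X by 2.50 d, more than that E. So a stock D, the resting state, stands behind E. The number does not change, since κ was read from X and already carries this holding back.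

Last comes the leak to J, which puts c below the full charge. The mean X at 1.25 d gives c = 96.4%.

At 3.0 d this reckoning gives 93.8%, with a room of 2.7 points left under c, against the 2 points a change must bring. Thursday's doubles the transfer coefficient of G and Saturday's doubles its saturation concentration. The X readings of the larch and cedar runs at 2.50 d, at charges 2.22 times apart, differ by 0.2 points, less than the 0.5 points of a reading, so this reckoning takes E as a small drag on L and expects Thursday's to stay inside that room. Saturday's raises the level towards which L is drawn, so this reckoning picks Saturday's.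

The forecast gives 93.5%, Saturday's, and 95% after Thursday's: “Doubling saturation roughly doubles L, which speeds X and reduces the leak”.

This flask gives 94.2%, with Saturday's best and 95.8% after Thursday's. In this flask L stands at 67.7% of saturation at 1.50 d. Thursday's gain of 1.6 points stays inside the room of 2.7 points, while Saturday's gain of 3.5 points goes beyond it, so X after Saturday's stands above the c read from the runs.

    G ⇌ L, rate k1*(csat - [L]) (kL = 0.110 min⁻¹)
    E + L → X (k = 0.349 M⁻¹ min⁻¹)
    E → J (k = 2.23 × 10⁻⁴ min⁻¹)
    L → Z (k = 0.00168 min⁻¹)
    E ⇌ D (K = 6.82, k = 0.117 min⁻¹)
    2 L → Q (k = 1.15 M⁻¹ min⁻¹)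

With 1.4 M of E and the same time, κ and c, read as independent of the charge, give 93.8% again; that flask gives 93.6%.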